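**Retrosynthetic overview**
1. The five stereocentres are split 2 + 2 + 1: C2/C3 come from the key step, C4/C5 from an asymmetric homoaldol addition, and the side-chain centre from an asymmetric alkene hydrogenation. The oxolane (ring atoms O1, C2–C5) is the only ring that is made, and it is made last.
2. Key disconnection: O1–C2 and C2–C3 of the oxolane. A (Z)-4-hydroxy enol carbamate (C5, C4, C3 and a formyl carbon parked on C3) condenses with 4-acetoxybenzaldehyde (C2), and the ring closes by C2–C3 bond formation.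
3. Enabling feature: C2 is a benzylic carbon bonded to ring O1 (aldehyde oxidation level, hence an O1=C2 oxocarbenium ion). C3, two atoms away from C5–O1, carries one H beside its methyl; a formyl group takes the place of this H, makes C3 an enol carbon, and is later extruded as CO with retention.
4. The enol carbamate comes from the aryl aldehyde and (E)-2-methylbut-2-enyl carbamate. The aryl aldehyde comes from 5-bromo-2-methoxyacetophenone by benzyl Grignard addition, dehydration, hydrogenation, protecting-group exchange and formylation.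
5. End game: decarbonylation, then methanolysis of the three aryl esters.

Key step: step 9

Assumption: (+)-sparteine is taken to induce with carbamate 10 the mirror image of the sense known for (−)-sparteine and (E)-but-2-enyl carbamate (lithiation, then titanation with inversion), and the (S)-phosphinooxazoline ligand is taken to give the (R)-alkane as with (E)-1,2-diphenylpropene; if either sense is reversed, the antipodal ligand is used.

**Step 1**
Reactants: 1 1-(5-bromo-2-methoxyphenyl)ethan-1-one; 2 (4-methoxybenzyl)magnesium chloride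
Product: 3 2-(5-bromo-2-methoxyphenyl)-1-(4-methoxyphenyl)propan-2-ol (racemic)
Conditions: THF, 0 °C → rt; aq. NH4Cl
Reagents that add atoms: none
Why: Grignard 1,2-addition of the benzylic organomagnesium to the methyl ketone (assisted by chelation to the ortho-methoxy group) should give the tertiary alcohol, whose new stereocentre is removed in the next step.

**Step 2**
Reactants: 3 2-(5-bromo-2-methoxyphenyl)-1-(4-methoxyphenyl)propan-2-ol
Product: 4 (E)-4-bromo-1-methoxy-2-[1-(4-methoxyphenyl)prop-1-en-2-yl]benzene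
Conditions: TsOH·H2O (cat.), toluene, reflux, Dean–Stark; crystallisation
Reagents that add atoms: none
Why: Acid-catalysed E1 dehydration under equilibrating conditions should favour the conjugated (E)-1,2-diarylpropene (aryl groups trans), which is purified by crystallisation.

**Step 3**
Reactants: 4 (E)-4-bromo-1-methoxy-2-[1-(4-methoxyphenyl)prop-1-en-2-yl]benzene
Product: 5 (R)-4-bromo-1-methoxy-2-[1-(4-methoxyphenyl)propan-2-yl]benzene
Conditions: [Ir(cod)(L)]BArF (1 mol %; L = (S)-4-tert-butyl-2-[2-(di-o-tolylphosphanyl)phenyl]-4,5-dihydro-1,3-oxazole; cod = cycloocta-1,5-diene; BArF = B[C6H3-3,5-(CF3)2]4), H2 (50 bar), CH2Cl2, rt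
Reagents that add atoms: none
Why: Iridium-catalysed asymmetric hydrogenation of unfunctionalised (E)-1,2-diarylpropenes with phosphinooxazoline ligands is the model reaction of this catalyst class, the chiral ligand selects the alkene face so that the (R)-benzylic centre should form, and the aryl bromide is not touched.

**Step 4**
Reactants: 5 (R)-4-bromo-1-methoxy-2-[1-(4-methoxyphenyl)propan-2-yl]benzene
Product: 6 (R)-4-bromo-2-[1-(4-hydroxyphenyl)propan-2-yl]phenol
Conditions: BBr3 (3 equiv), CH2Cl2, −78 °C → rt; H2O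
Reagents that add atoms: none
Why: BBr3 cleaves both aryl methyl ethers by Lewis-acid-assisted SN2 demethylation without touching the aryl bromide or the stereocentre.

**Step 5**
Reactants: 6 (R)-4-bromo-2-[1-(4-hydroxyphenyl)propan-2-yl]phenol
Product: 7 (R)-4-bromo-2-[1-(4-pivaloyloxyphenyl)propan-2-yl]phenyl pivalate
Conditions: PivCl, Et3N, DMAP (cat.), CH2Cl2, 0 °C → rt
Reagents that add atoms: pivaloyl chloride, CC(C)(C)C(Cl)=O
Why: DMAP-catalysed O-acylation converts both phenols into pivalates, which make the arenes less electron-rich and should survive the later organotitanium, Lewis acid and rhodium steps.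

**Step 6**
Reactants: 7 (R)-4-bromo-2-[1-(4-pivaloyloxyphenyl)propan-2-yl]phenyl pivalate
Product: 8 (R)-4-formyl-2-[1-(4-pivaloyloxyphenyl)propan-2-yl]phenyl pivalate
Conditions: Pd(OAc)2 (1 mol %), di(1-adamantyl)-n-butylphosphine (3 mol %), CO/H2 (1:1, 5 bar), TMEDA, toluene, 100 °C
Reagents that add atoms: carbon monoxide, [C-]#[O+]
Why: Palladium-catalysed reductive carbonylation (formylation) of aryl bromides with synthesis gas tolerates aryl esters and should install the aldehyde para to the pivaloyloxy group.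

**Step 7**
Reactants: 9 (E)-2-methylbut-2-en-1-ol
Product: 10 (E)-2-methylbut-2-en-1-yl N,N-diisopropylcarbamate
Conditions: NaH, THF, 0 °C; iPr2NCOCl, reflux
Reagents that add atoms: N,N-diisopropylcarbamoyl chloride, CC(C)N(C(C)C)C(Cl)=O
Why: O-carbamoylation of the sodium alkoxide gives the allyl carbamate needed for α-lithiation and leaves the (E)-alkene unchanged.

**Step 8**
Reactants: 10 (E)-2-methylbut-2-en-1-yl N,N-diisopropylcarbamate; 8 (R)-4-formyl-2-[1-(4-pivaloyloxyphenyl)propan-2-yl]phenyl pivalate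
Product: 13 (1Z,3R,4R)-4-hydroxy-2,3-dimethyl-4-{4-pivaloyloxy-3-[(2R)-1-(4-pivaloyloxyphenyl)propan-2-yl]phenyl}but-1-en-1-yl N,N-diisopropylcarbamate, via lithiocarbamate 11 (not isolated), via allyltitanium 12 (not isolated)
Conditions: 10 (1.5 equiv), n-BuLi, (+)-sparteine, pentane–cyclohexane, −78 °C, 3 h; Ti(OiPr)4 (4 equiv); 8 in toluene, −78 °C; aq. HCl
Reagents that add atoms: none
Why: In this Hoppe asymmetric homoaldol reaction, sparteine-mediated lithiation next to the carbamate oxygen, titanation with inversion and γ-addition of the allyltitanium to the aldehyde through a chair Zimmerman–Traxler transition state should give the (Z)-enol carbamate with anti C3/C4, both centres being set by the chiral diamine because the remote side-chain centre does not bias the aldehyde.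

**Step 9**
Reactants: 13 (1Z,3R,4R)-4-hydroxy enol carbamate; 14 4-formylphenyl acetate
Product: 17 (2R,3R,4R,5R)-2-(4-acetoxyphenyl)-3-formyl-3,4-dimethyl-5-{4-pivaloyloxy-3-[(2R)-1-(4-pivaloyloxyphenyl)propan-2-yl]phenyl}oxolane, via hemiacetal 15 (not isolated), via oxocarbenium ion 16 (not isolated)
Conditions: 14 (1.5 equiv), BF3·OEt2 (1.5 equiv), CH2Cl2, −78 → 0 °C; sat. aq. NaHCO3
Reagents that add atoms: none
Why: BF3 converts hemiacetal 15 into the (E)-oxocarbenium ion 16 (O1=C2), the enol-carbamate carbon (future C3) attacks its carbon in a Mukaiyama-aldol-type (Prins-type) closure, and the resulting carbamoyloxy carbenium ion collapses to the formyl group with loss of the carbamoyl unit as diisopropylcarbamic acid. The closest known reaction type is the Lewis-acid condensation of (Z)-anti-4-hydroxyalk-1-enyl carbamates (homoaldol adducts) with aldehydes to oxolane-3-carbaldehydes, and mechanistically the Lewis-acid ring contraction of cyclic vinyl acetals, which runs through the same ion pair. The oxolane closes in the 5-(enol-exo)-endo-trig mode, with the O1=C2 bond inside and the enol double bond outside the new ring. C2 is controlled by the (E)-geometry of the oxocarbenium ion and the pseudo-equatorial C5 aryl group in the envelope transition state, which should place the two aryl groups cis; C3 is controlled by allylic 1,3-strain in the (Z)-enol carbamate, which holds the C4–H bond in the enol plane so that C2 adds to the face that leaves the C3 methyl cis to the C4 methyl and the formyl group trans to it. The step needs ionisation at the hemiacetal and not at the benzylic C5–O bond, and no later scrambling of C2; the three acyloxy groups (weaker donors than ether groups) should secure both, and the quaternary C3 cannot epimerise.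

**Step 10**
Reactants: 17 (2R,3R,4R,5R)-3-formyl oxolane
Product: 18 4-[(2S,3S,4R,5R)-3,4-dimethyl-5-{4-pivaloyloxy-3-[(2R)-1-(4-pivaloyloxyphenyl)propan-2-yl]phenyl}oxolan-2-yl]phenyl acetate
Conditions: RhCl(PPh3)3 (1.2 equiv), PhCN, 150 °C
Reagents that add atoms: none
Why: Tsuji–Wilkinson decarbonylation (oxidative addition into the formyl C–H bond, CO de-insertion, C–H reductive elimination) is known to replace a formyl group on a quaternary carbon by hydrogen with retention, so C3 should keep its methyl cis to the C4 methyl and trans to the C2 aryl group.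

**Step 11**
Reactants: 18 triester of the target
Product: 19 4-[(2S,3S,4R,5R)-5-{4-hydroxy-3-[(2R)-1-(4-hydroxyphenyl)propan-2-yl]phenyl}-3,4-dimethyloxolan-2-yl]phenol (CNP0232576.1)
Conditions: K2CO3 (0.5 equiv), MeOH–THF, 40 °C; aq. NH4Cl
Reagents that add atoms: none
Why: Base-catalysed transesterification with methanol should cleave the aryl acetate and both aryl pivalates under conditions that leave the 2,5-diaryloxolane and all five stereocentres untouched.

**Compound list**
1 | 1-(5-bromo-2-methoxyphenyl)ethan-1-one | COc1ccc(Br)cc1C(C)=O | starting material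
2 | (4-methoxybenzyl)magnesium chloride (THF solution) | COc1ccc(C[Mg]Cl)cc1 | starting material
3 | 2-(5-bromo-2-methoxyphenyl)-1-(4-methoxyphenyl)propan-2-ol (racemic) | COc1ccc(Br)cc1C(C)(O)Cc1ccc(OC)cc1 | intermediate
4 | (E)-4-bromo-1-methoxy-2-[1-(4-methoxyphenyl)prop-1-en-2-yl]benzene | COc1ccc(Br)cc1/C(C)=C/c1ccc(OC)cc1 | intermediate
5 | (R)-4-bromo-1-methoxy-2-[1-(4-methoxyphenyl)propan-2-yl]benzene | COc1ccc(Br)cc1[C@H](C)Cc1ccc(OC)cc1 | intermediate
6 | (R)-4-bromo-2-[1-(4-hydroxyphenyl)propan-2-yl]phenol | Oc1ccc(Br)cc1[C@H](C)Cc1ccc(O)cc1 | intermediate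
7 | (R)-4-bromo-2-[1-(4-pivaloyloxyphenyl)propan-2-yl]phenyl pivalate | CC(C)(C)C(=O)Oc1ccc(Br)cc1[C@H](C)Cc1ccc(OC(=O)C(C)(C)C)cc1 | intermediate
8 | (R)-4-formyl-2-[1-(4-pivaloyloxyphenyl)propan-2-yl]phenyl pivalate | CC(C)(C)C(=O)Oc1ccc(C=O)cc1[C@H](C)Cc1ccc(OC(=O)C(C)(C)C)cc1 | intermediate
9 | (E)-2-methylbut-2-en-1-ol | C/C=C(\C)CO | starting material
10 | (E)-2-methylbut-2-en-1-yl N,N-diisopropylcarbamate | C/C=C(\C)COC(=O)N(C(C)C)C(C)C | intermediate
11 | (R,E)-1-lithio-2-methylbut-2-en-1-yl N,N-diisopropylcarbamate, (+)-sparteine complex | C/C=C(\C)[C@@H]([Li])OC(=O)N(C(C)C)C(C)C | intermediate (not isolated)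
12 | (S,E)-2-methyl-1-(triisopropoxytitanio)but-2-en-1-yl N,N-diisopropylcarbamate | C/C=C(\C)[C@H]([Ti](OC(C)C)(OC(C)C)OC(C)C)OC(=O)N(C(C)C)C(C)C | intermediate (not isolated)
13 | (1Z,3R,4R)-4-hydroxy-2,3-dimethyl-4-{4-pivaloyloxy-3-[(2R)-1-(4-pivaloyloxyphenyl)propan-2-yl]phenyl}but-1-en-1-yl N,N-diisopropylcarbamate | C[C@@H]([C@@H](O)c1ccc(OC(=O)C(C)(C)C)c([C@H](C)Cc2ccc(OC(=O)C(C)(C)C)cc2)c1)/C(C)=C\OC(=O)N(C(C)C)C(C)C | intermediate
14 | 4-formylphenyl acetate | CC(=O)Oc1ccc(C=O)cc1 | starting material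
15 | hemiacetal of 13 with 14 (both epimers at the hemiacetal carbon) | C[C@@H]([C@@H](OC(O)c1ccc(OC(C)=O)cc1)c1ccc(OC(=O)C(C)(C)C)c([C@H](C)Cc2ccc(OC(=O)C(C)(C)C)cc2)c1)/C(C)=C\OC(=O)N(C(C)C)C(C)C | intermediate (not isolated)
16 | (E)-oxocarbenium ion, hydroxytrifluoroborate salt | C[C@@H]([C@@H](/[O+]=C/c1ccc(OC(C)=O)cc1)c1ccc(OC(=O)C(C)(C)C)c([C@H](C)Cc2ccc(OC(=O)C(C)(C)C)cc2)c1)/C(C)=C\OC(=O)N(C(C)C)C(C)C.O[B-](F)(F)F | intermediate (not isolated)
17 | (2R,3R,4R,5R)-2-(4-acetoxyphenyl)-3-formyl-3,4-dimethyl-5-{4-pivaloyloxy-3-[(2R)-1-(4-pivaloyloxyphenyl)propan-2-yl]phenyl}oxolane (aryl groups cis; formyl cis to the C2 aryl; the two methyls cis) | C[C@@H]1[C@](C=O)(C)[C@@H](c2ccc(OC(C)=O)cc2)O[C@H]1c1ccc(OC(=O)C(C)(C)C)c([C@H](C)Cc2ccc(OC(=O)C(C)(C)C)cc2)c1 | intermediate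
18 | 4-[(2S,3S,4R,5R)-3,4-dimethyl-5-{4-pivaloyloxy-3-[(2R)-1-(4-pivaloyloxyphenyl)propan-2-yl]phenyl}oxolan-2-yl]phenyl acetate | C[C@@H]1[C@H](C)[C@@H](c2ccc(OC(C)=O)cc2)O[C@H]1c1ccc(OC(=O)C(C)(C)C)c([C@H](C)Cc2ccc(OC(=O)C(C)(C)C)cc2)c1 | intermediate
19 | 4-[(2S,3S,4R,5R)-5-{4-hydroxy-3-[(2R)-1-(4-hydroxyphenyl)propan-2-yl]phenyl}-3,4-dimethyloxolan-2-yl]phenol | C[C@@H]1[C@H](C)[C@@H](c2ccc(O)cc2)O[C@H]1c1ccc(O)c([C@H](C)Cc2ccc(O)cc2)c1 | target

**Step count and risks**
Total steps: 11. Longest linear sequence: 10 (steps 1–6, then 8–11); step 7 is a side branch.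

Step 8, asymmetric homoaldol. The lithiated 2-methyl-substituted carbamate may not be enriched or held in one configuration on the sparteine complex, so that facial control is lost and both anti adducts form (diastereomers with respect to the side-chain centre); attack at the α-carbon may also compete. The fallback sets out from aldehyde 8 and uses (E)-but-2-en-1-yl N,N-diisopropylcarbamate F1 (made from (E)-but-2-en-1-ol as in step 7), for which enrichment of the lithium–sparteine complex by crystallisation is established. With (+)-sparteine and Ti(OiPr)4 as in step 8 this should give the (1Z,3R,4R) adduct F2. Condensation of F2 with 14 under BF3·OEt2 as in step 9 should give the 3-formyl oxolane without the C3 methyl F3, whose C3 configuration does not matter. Methylation of its potassium enolate (KN(SiMe3)2, THF, −78 °C; MeI), expected anti to the C2 aryl group, comes back to the route at 17.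

Step 9, key cyclisation. BF3 may ionise the free benzylic alcohol of 13, or the water equivalent set free may hydrolyse the enol carbamate, before the hemiacetal ionises; closure through the other enol rotamer would also erode the C3 configuration. The fallback sets out from 13 and generates the same oxocarbenium ion by oxidative C–H cleavage instead of condensation. O-Alkylation with 4-[(tert-butyldimethylsilyl)oxy]benzyl bromide (AgOTf, 2,6-di-tert-butyl-4-methylpyridine, CH2Cl2) gives the benzyl ether F4. DDQ (2,6-dichloropyridine, LiClO4, 1,2-dichloroethane) abstracts hydride from the electron-rich benzylic ether carbon, without Lewis acid or water, and the ion closes to the silyl-protected formyl oxolane F5. RhCl(PPh3)3 as in step 10 gives the decarbonylated silyl ether F6, and K2CO3 in MeOH cleaves both pivalates and the aryl silyl ether, coming back at target 19.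

Step 10, decarbonylation. CO extrusion at the crowded quaternary carbon may be slow, and the tertiary alkylrhodium intermediate may undergo β-hydride elimination to alkenes instead of C–H reductive elimination. The fallback needs no decarbonylation: it sets out from aldehyde 8 and runs through F2 and F3 of the fallback to step 8. F3 is equilibrated at C3 (DBU, toluene) toward the epimer F7 with the formyl group trans to the C2 aryl and cis to the C4 methyl; the epimers are separated and the other one is recycled. NaBH4 (THF–EtOH, −20 °C) gives the primary alcohol F8, and MsCl/Et3N gives the mesylate F9. LiAlH4 (THF, reflux) reduces the C–OMs group to the C3 methyl and cleaves the three esters, coming back at target 19.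

**Further compounds**
F1 | step 8 | (E)-but-2-en-1-yl N,N-diisopropylcarbamate | C/C=C/COC(=O)N(C(C)C)C(C)C
F2 | step 8 | (1Z,3R,4R)-4-hydroxy-3-methyl-4-{4-pivaloyloxy-3-[(2R)-1-(4-pivaloyloxyphenyl)propan-2-yl]phenyl}but-1-en-1-yl N,N-diisopropylcarbamate | C[C@@H]([C@@H](O)c1ccc(OC(=O)C(C)(C)C)c([C@H](C)Cc2ccc(OC(=O)C(C)(C)C)cc2)c1)/C=C\OC(=O)N(C(C)C)C(C)C
F3 | step 8 | (2S,3R,4R,5R)-2-(4-acetoxyphenyl)-3-formyl-4-methyl-5-{4-pivaloyloxy-3-[(2R)-1-(4-pivaloyloxyphenyl)propan-2-yl]phenyl}oxolane (formyl cis to the C2 aryl) | C[C@@H]1[C@@H](C=O)[C@@H](c2ccc(OC(C)=O)cc2)O[C@H]1c1ccc(OC(=O)C(C)(C)C)c([C@H](C)Cc2ccc(OC(=O)C(C)(C)C)cc2)c1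
F4 | step 9 | (1Z,3R,4R)-4-{4-[(tert-butyldimethylsilyl)oxy]benzyloxy}-2,3-dimethyl-4-{4-pivaloyloxy-3-[(2R)-1-(4-pivaloyloxyphenyl)propan-2-yl]phenyl}but-1-en-1-yl N,N-diisopropylcarbamate | C[C@@H]([C@@H](OCc1ccc(O[Si](C)(C)C(C)(C)C)cc1)c1ccc(OC(=O)C(C)(C)C)c([C@H](C)Cc2ccc(OC(=O)C(C)(C)C)cc2)c1)/C(C)=C\OC(=O)N(C(C)C)C(C)C
F5 | step 9 | (2R,3R,4R,5R)-2-{4-[(tert-butyldimethylsilyl)oxy]phenyl}-3-formyl-3,4-dimethyl-5-{4-pivaloyloxy-3-[(2R)-1-(4-pivaloyloxyphenyl)propan-2-yl]phenyl}oxolane | C[C@@H]1[C@](C=O)(C)[C@@H](c2ccc(O[Si](C)(C)C(C)(C)C)cc2)O[C@H]1c1ccc(OC(=O)C(C)(C)C)c([C@H](C)Cc2ccc(OC(=O)C(C)(C)C)cc2)c1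
F6 | step 9 | (2S,3S,4R,5R)-2-{4-[(tert-butyldimethylsilyl)oxy]phenyl}-3,4-dimethyl-5-{4-pivaloyloxy-3-[(2R)-1-(4-pivaloyloxyphenyl)propan-2-yl]phenyl}oxolane | C[C@@H]1[C@H](C)[C@@H](c2ccc(O[Si](C)(C)C(C)(C)C)cc2)O[C@H]1c1ccc(OC(=O)C(C)(C)C)c([C@H](C)Cc2ccc(OC(=O)C(C)(C)C)cc2)c1
F7 | step 10 | C3 epimer of F3 (formyl trans to the C2 aryl and cis to the C4 methyl) | C[C@@H]1[C@H](C=O)[C@@H](c2ccc(OC(C)=O)cc2)O[C@H]1c1ccc(OC(=O)C(C)(C)C)c([C@H](C)Cc2ccc(OC(=O)C(C)(C)C)cc2)c1
F8 | step 10 | 3-(hydroxymethyl) oxolane from F7 | C[C@@H]1[C@H](CO)[C@@H](c2ccc(OC(C)=O)cc2)O[C@H]1c1ccc(OC(=O)C(C)(C)C)c([C@H](C)Cc2ccc(OC(=O)C(C)(C)C)cc2)c1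
F9 | step 10 | methanesulfonate of F8 | C[C@@H]1[C@H](COS(C)(=O)=O)[C@@H](c2ccc(OC(C)=O)cc2)O[C@H]1c1ccc(OC(=O)C(C)(C)C)c([C@H](C)Cc2ccc(OC(=O)C(C)(C)C)cc2)c1
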